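**Retrosynthetic overview** (germacrane numbering: ring C1–C10, lactone C11–C13, C14 on C10, C15 on C4)
1. Target 21 ⇒ aldehyde–allylboronate 19: the C7–C8 bond and the C12–O8 lactone bond close together in the last step (ten-membered carbocycle and α-methylene lactone at once, epoxide and both acetates already in place).
2. 19 ⇒ ynoate 14 (syn-hydroalumination/CH2Bpin homologation gives the geometry-defined allyl donor; both acetates put on together) ⇒ epoxy aldehyde 12 + methyl propiolate 13 (C6–C7, sets C6).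
3. 12 ⇒ dienoate 9 (reduction, Sharpless epoxidation for C4/C5, oxidation) ⇒ enal 6 + silyl dienolate 8 (vinylogous aldol, C2–C3, sets C2).
4. 6 ⇒ but-3-yn-1-ol 1 (carboalumination fixes the (E)-C1=C10 alkene).
5. Ring order: epoxide (step 7), then carbocycle and lactone together (step 13).

Assumption: the (S,S)-bisphosphoramide/SiCl4 catalyst and the (S,S)-ProPhenol/Me2Zn catalyst are taken as the enantiomers that deliver the nucleophile to the Si face of aldehydes 6 and 12; if either sense is the reverse, the mirror-image ligand is used.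

Step 1
Reactants: 1 but-3-yn-1-ol
Product: 2 tert-butyl(but-3-yn-1-yloxy)dimethylsilane
Conditions: TBSCl, imidazole, CH2Cl2, 0 °C → rt
Reagents that add atoms: tert-butyldimethylsilyl chloride, C[Si](C)(Cl)C(C)(C)C
Why: Routine silyl ether protection of the primary alcohol (future C8–OH); no stereocenter is involved.

Step 2
Reactants: 2 tert-butyl(but-3-yn-1-yloxy)dimethylsilane
Product: 5 (2E)-5-(tert-butyldimethylsilyloxy)-3-methylpent-2-en-1-ol, via alkenylalane 3 (not isolated), via lithium alkenylalanate 4 (not isolated)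
Conditions: Me3Al, Cp2ZrCl2 (20 mol%), CH2Cl2, 0 °C → rt; then n-BuLi, (CH2O)n, THF, −30 °C → rt
Reagents that add atoms: trimethylaluminium, C[Al](C)C; paraformaldehyde (formaldehyde unit), C=O
Why: Negishi zirconium-catalysed carboalumination adds Me and Al syn across the terminal alkyne with Me on the internal carbon, and the alanate is hydroxymethylated with retention, which fixes the (E)-trisubstituted C1=C10 alkene.

Step 3
Reactants: 5 (2E)-5-(tert-butyldimethylsilyloxy)-3-methylpent-2-en-1-ol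
Product: 6 (2E)-5-(tert-butyldimethylsilyloxy)-3-methylpent-2-enal
Conditions: MnO2, CH2Cl2, rt
Reagents that add atoms: none
Why: Allylic alcohol oxidation with MnO2 stops at the enal and leaves the alkene geometry and the silyl ether untouched.

Step 4
Reactants: 7 methyl 3-methylbut-2-enoate
Product: 8 tert-butyl[(1-methoxy-3-methylbuta-1,3-dien-1-yl)oxy]dimethylsilane
Conditions: LiN(i-Pr)2, THF, −78 °C; then TBSCl, DMPU, −78 °C → rt
Reagents that add atoms: tert-butyldimethylsilyl chloride, C[Si](C)(Cl)C(C)(C)C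
Why: γ-Deprotonation of the senecioate ester and O-silylation (silyl dienolate formation) give the vinylogous ketene acetal; its geometry is of no consequence.

Step 5
Reactants: 6 (2E)-5-(tert-butyldimethylsilyloxy)-3-methylpent-2-enal; 8 tert-butyl[(1-methoxy-3-methylbuta-1,3-dien-1-yl)oxy]dimethylsilane
Product: 9 methyl (2E,5S,6E)-9-(tert-butyldimethylsilyloxy)-5-hydroxy-3,7-dimethylnona-2,6-dienoate
Conditions: SiCl4, (S,S)-bisphosphoramide [pentane-1,5-diyl-bridged bis(N-methylphosphoramide) of (S)-N,N'-dimethyl-1,1'-binaphthyl-2,2'-diamine] (2 mol%), i-Pr2NEt (10 mol%), CH2Cl2, −78 °C; aq. NaHCO3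
Reagents that add atoms: none
Why: Lewis-base-activated SiCl4 vinylogous Mukaiyama aldol reaction, in which the dienolate attacks through its γ-CH2 in an open transition state to give the (E)-enoate while the chiral phosphoramide-bound silicon cation exposes only the Si face of the enal, so C2 is formed as (S).

Step 6
Reactants: 9 methyl (2E,5S,6E)-9-(tert-butyldimethylsilyloxy)-5-hydroxy-3,7-dimethylnona-2,6-dienoate
Product: 10 (2E,5S,6E)-9-(tert-butyldimethylsilyloxy)-3,7-dimethylnona-2,6-diene-1,5-diol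
Conditions: i-Bu2AlH, CH2Cl2, −78 °C; aq. potassium sodium tartrate
Reagents that add atoms: none
Why: 1,2-Reduction of the conjugated ester by i-Bu2AlH gives the primary allylic alcohol without touching the alkenes, the silyl ether or the C2 stereocenter.

Step 7
Reactants: 10 (2E,5S,6E)-9-(tert-butyldimethylsilyloxy)-3,7-dimethylnona-2,6-diene-1,5-diol
Product: 11 [(2R,3R)-3-[(2S,3E)-6-(tert-butyldimethylsilyloxy)-2-hydroxy-4-methylhex-3-en-1-yl]-3-methyloxiran-2-yl]methanol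
Conditions: Ti(Oi-Pr)4 (10 mol%), D-(−)-diethyl tartrate (12 mol%), t-BuOOH, 4 Å MS, CH2Cl2, −20 °C
Reagents that add atoms: tert-butyl hydroperoxide, CC(C)(C)OO
Why: Sharpless asymmetric epoxidation, in which the titanium D-(−)-tartrate catalyst epoxidizes the primary allylic alcohol olefin on the face that gives the (2R,3R)-epoxy alcohol (C4 R, C5 R), while the C1=C10 olefin is spared because its (S)-carbinol at C2 is the slow-reacting enantiomer for this tartrate and carries a cis substituent.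

Step 8
Reactants: 11 [(2R,3R)-3-[(2S,3E)-6-(tert-butyldimethylsilyloxy)-2-hydroxy-4-methylhex-3-en-1-yl]-3-methyloxiran-2-yl]methanol
Product: 12 (2S,3R)-3-[(2S,3E)-6-(tert-butyldimethylsilyloxy)-2-hydroxy-4-methylhex-3-en-1-yl]-3-methyloxirane-2-carbaldehyde
Conditions: TEMPO (2,2,6,6-tetramethylpiperidin-1-oxyl, 10 mol%), PhI(OAc)2, CH2Cl2, rt
Reagents that add atoms: none
Why: Oxoammonium (TEMPO/PhI(OAc)2) oxidation is selective for the primary over the secondary alcohol and is mild enough for an α,β-epoxy aldehyde (the oxirane CH changes descriptor only because CHO outranks the ring carbon).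

Step 9
Reactants: 12 (2S,3R)-3-[(2S,3E)-6-(tert-butyldimethylsilyloxy)-2-hydroxy-4-methylhex-3-en-1-yl]-3-methyloxirane-2-carbaldehyde; 13 methyl prop-2-ynoate
Product: 14 methyl (4S)-4-hydroxy-4-[(2R,3R)-3-[(2S,3E)-6-(tert-butyldimethylsilyloxy)-2-hydroxy-4-methylhex-3-en-1-yl]-3-methyloxiran-2-yl]but-2-ynoate
Conditions: Me2Zn, (S,S)-ProPhenol [2,6-bis{[(2S)-2-(hydroxydiphenylmethyl)pyrrolidin-1-yl]methyl}-4-methylphenol] (20 mol%), Ph3PO (40 mol%), toluene, 0 °C
Reagents that add atoms: none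
Why: Catalytic asymmetric zinc alkynylation of an aldehyde, in which the zinc acetylide of 13 adds to the Si face under catalyst control, a sense that Cram-chelate control through the epoxide oxygen also favours, so C6 is set as (S), threo to the epoxide.

Step 10
Reactants: 14 methyl (4S)-4-hydroxy-4-[(2R,3R)-3-[(2S,3E)-6-(tert-butyldimethylsilyloxy)-2-hydroxy-4-methylhex-3-en-1-yl]-3-methyloxiran-2-yl]but-2-ynoate
Product: 16 methyl (4S)-4-acetoxy-4-[(2R,3R)-3-[(2S,3E)-2-acetoxy-6-hydroxy-4-methylhex-3-en-1-yl]-3-methyloxiran-2-yl]but-2-ynoate, via silyl diacetate 15 (not isolated)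
Conditions: Ac2O, pyridine, 4-(dimethylamino)pyridine (5 mol%), THF, 0 °C → rt; MeOH; then HF·pyridine, 0 °C
Reagents that add atoms: acetic anhydride, CC(=O)OC(C)=O
Why: Acylation installs both target acetates (C2 and C6) at once, and buffered HF·pyridine then cleaves only the primary silyl ether (fluoride desilylation) without opening the epoxide.

Step 11
Reactants: 16 methyl (4S)-4-acetoxy-4-[(2R,3R)-3-[(2S,3E)-2-acetoxy-6-hydroxy-4-methylhex-3-en-1-yl]-3-methyloxiran-2-yl]but-2-ynoate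
Product: 18 methyl (2Z,4S)-4-acetoxy-4-[(2R,3R)-3-[(2S,3E)-2-acetoxy-6-hydroxy-4-methylhex-3-en-1-yl]-3-methyloxiran-2-yl]-2-[(4,4,5,5-tetramethyl-1,3,2-dioxaborolan-2-yl)methyl]but-2-enoate, via α-alumino enoate 17 (not isolated)
Conditions: i-Bu2AlH (2.2 equiv), HMPA (hexamethylphosphoric triamide), THF, −20 → 0 °C; then ICH2Bpin, 0 °C → rt; aq. potassium sodium tartrate
Reagents that add atoms: 2-(iodomethyl)-4,4,5,5-tetramethyl-1,3,2-dioxaborolane, ICB1OC(C)(C)C(C)(C)O1
Why: The HMPA-complexed hydride adds 1,4 and syn to the ynoate (hydroalumination, H on C7, Al on C11) faster than it attacks the acetates, and the alkenyl group then moves to boron and shifts onto CH2 with loss of iodide (Matteson-type 1,2-metallate homologation) with retention, giving the allylboronate with C6 cis to CO2Me.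

Step 12
Reactants: 18 methyl (2Z,4S)-4-acetoxy-4-[(2R,3R)-3-[(2S,3E)-2-acetoxy-6-hydroxy-4-methylhex-3-en-1-yl]-3-methyloxiran-2-yl]-2-[(4,4,5,5-tetramethyl-1,3,2-dioxaborolan-2-yl)methyl]but-2-enoate
Product: 19 methyl (2Z,4S)-4-acetoxy-4-[(2R,3R)-3-[(2S,3E)-2-acetoxy-4-methyl-6-oxohex-3-en-1-yl]-3-methyloxiran-2-yl]-2-[(4,4,5,5-tetramethyl-1,3,2-dioxaborolan-2-yl)methyl]but-2-enoate
Conditions: Dess–Martin periodinane, NaHCO3, CH2Cl2, 0 °C
Reagents that add atoms: none
Why: Buffered Dess–Martin oxidation gives the β,γ-unsaturated aldehyde (C8) without double-bond migration and does not touch the pinacol allylboronate, which is unreactive toward aldehydes at this temperature.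

Step 13
Reactants: 19 methyl (2Z,4S)-4-acetoxy-4-[(2R,3R)-3-[(2S,3E)-2-acetoxy-4-methyl-6-oxohex-3-en-1-yl]-3-methyloxiran-2-yl]-2-[(4,4,5,5-tetramethyl-1,3,2-dioxaborolan-2-yl)methyl]but-2-enoate
Product: 21 (2S,4R,5R,6S,7R,8S)-2,6-diacetoxy-4,5-epoxygermacra-1(10)E,11(13)-dien-12,8-olide, via O-boryl hydroxy ester 20 (not isolated)
Conditions: toluene (2 mM), 2,6-di-tert-butyl-4-methylphenol (cat.), 95 °C, 48 h
Reagents that add atoms: none
Why: Proposed new method: thermal intramolecular allylboration through a closed chair (Zimmerman–Traxler) transition state, where the C6 substituent trans to CH2B sits equatorial and so gives the anti adduct (H7/H8 trans, the trans-fused lactone), allylic 1,3-strain against the cis ester holds H6 in the alkene plane so that the aldehyde, tethered through C5, reaches C7 on the face opposite the acetate (C7 R, hence C8 S), and the resulting O8–B borate then attacks the neighbouring acrylate ester to close the lactone with loss of MeOBpin; the closest known reaction type is the intermolecular tandem allylboration–lactonization of 2-alkoxycarbonyl allylboronates with aldehydes, here carried over to a ten-membered ring closure.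

**Compound list**
1 | but-3-yn-1-ol | C#CCCO | starting material
2 | tert-butyl(but-3-yn-1-yloxy)dimethylsilane | C#CCCO[Si](C)(C)C(C)(C)C | intermediate
3 | [(1E)-4-(tert-butyldimethylsilyloxy)-2-methylbut-1-en-1-yl]dimethylalane | C[Al](C)/C=C(\C)CCO[Si](C)(C)C(C)(C)C | intermediate
4 | lithium butyl[(1E)-4-(tert-butyldimethylsilyloxy)-2-methylbut-1-en-1-yl]dimethylalanate | [Li+].CCCC[Al-](C)(C)/C=C(\C)CCO[Si](C)(C)C(C)(C)C | intermediate
5 | (2E)-5-(tert-butyldimethylsilyloxy)-3-methylpent-2-en-1-ol | OC/C=C(\C)CCO[Si](C)(C)C(C)(C)C | intermediate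
6 | (2E)-5-(tert-butyldimethylsilyloxy)-3-methylpent-2-enal | O=C/C=C(\C)CCO[Si](C)(C)C(C)(C)C | intermediate
7 | methyl 3-methylbut-2-enoate | COC(=O)C=C(C)C | starting material
8 | tert-butyl[(1-methoxy-3-methylbuta-1,3-dien-1-yl)oxy]dimethylsilane (ketene acetal geometry not defined) | C=C(C)C=C(OC)O[Si](C)(C)C(C)(C)C | intermediate
9 | methyl (2E,5S,6E)-9-(tert-butyldimethylsilyloxy)-5-hydroxy-3,7-dimethylnona-2,6-dienoate | COC(=O)/C=C(\C)C[C@H](O)/C=C(\C)CCO[Si](C)(C)C(C)(C)C | intermediate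
10 | (2E,5S,6E)-9-(tert-butyldimethylsilyloxy)-3,7-dimethylnona-2,6-diene-1,5-diol | OC/C=C(\C)C[C@H](O)/C=C(\C)CCO[Si](C)(C)C(C)(C)C | intermediate
11 | [(2R,3R)-3-[(2S,3E)-6-(tert-butyldimethylsilyloxy)-2-hydroxy-4-methylhex-3-en-1-yl]-3-methyloxiran-2-yl]methanol | OC[C@H]1O[C@]1(C)C[C@H](O)/C=C(\C)CCO[Si](C)(C)C(C)(C)C | intermediate
12 | (2S,3R)-3-[(2S,3E)-6-(tert-butyldimethylsilyloxy)-2-hydroxy-4-methylhex-3-en-1-yl]-3-methyloxirane-2-carbaldehyde | O=C[C@H]1O[C@]1(C)C[C@H](O)/C=C(\C)CCO[Si](C)(C)C(C)(C)C | intermediate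
13 | methyl prop-2-ynoate | C#CC(=O)OC | starting material
14 | methyl (4S)-4-hydroxy-4-[(2R,3R)-3-[(2S,3E)-6-(tert-butyldimethylsilyloxy)-2-hydroxy-4-methylhex-3-en-1-yl]-3-methyloxiran-2-yl]but-2-ynoate | COC(=O)C#C[C@H](O)[C@H]1O[C@]1(C)C[C@H](O)/C=C(\C)CCO[Si](C)(C)C(C)(C)C | intermediate
15 | methyl (4S)-4-acetoxy-4-[(2R,3R)-3-[(2S,3E)-2-acetoxy-6-(tert-butyldimethylsilyloxy)-4-methylhex-3-en-1-yl]-3-methyloxiran-2-yl]but-2-ynoate | COC(=O)C#C[C@H](OC(C)=O)[C@H]1O[C@]1(C)C[C@H](OC(C)=O)/C=C(\C)CCO[Si](C)(C)C(C)(C)C | intermediate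
16 | methyl (4S)-4-acetoxy-4-[(2R,3R)-3-[(2S,3E)-2-acetoxy-6-hydroxy-4-methylhex-3-en-1-yl]-3-methyloxiran-2-yl]but-2-ynoate | COC(=O)C#C[C@H](OC(C)=O)[C@H]1O[C@]1(C)C[C@H](OC(C)=O)/C=C(\C)CCO | intermediate
17 | methyl (2E,4S)-4-acetoxy-2-(diisobutylalumanyl)-4-[(2R,3R)-3-[(2S,3E)-2-acetoxy-6-(diisobutylalumanyloxy)-4-methylhex-3-en-1-yl]-3-methyloxiran-2-yl]but-2-enoate | COC(=O)/C([Al](CC(C)C)CC(C)C)=C\[C@H](OC(C)=O)[C@H]1O[C@]1(C)C[C@H](OC(C)=O)/C=C(\C)CCO[Al](CC(C)C)CC(C)C | intermediate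
18 | methyl (2Z,4S)-4-acetoxy-4-[(2R,3R)-3-[(2S,3E)-2-acetoxy-6-hydroxy-4-methylhex-3-en-1-yl]-3-methyloxiran-2-yl]-2-[(4,4,5,5-tetramethyl-1,3,2-dioxaborolan-2-yl)methyl]but-2-enoate | COC(=O)/C(CB1OC(C)(C)C(C)(C)O1)=C\[C@H](OC(C)=O)[C@H]1O[C@]1(C)C[C@H](OC(C)=O)/C=C(\C)CCO | intermediate
19 | methyl (2Z,4S)-4-acetoxy-4-[(2R,3R)-3-[(2S,3E)-2-acetoxy-4-methyl-6-oxohex-3-en-1-yl]-3-methyloxiran-2-yl]-2-[(4,4,5,5-tetramethyl-1,3,2-dioxaborolan-2-yl)methyl]but-2-enoate | COC(=O)/C(CB1OC(C)(C)C(C)(C)O1)=C\[C@H](OC(C)=O)[C@H]1O[C@]1(C)C[C@H](OC(C)=O)/C=C(\C)CC=O | intermediate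
20 | methyl 2-[(2S,4R,5R,6S,7R,8S)-2,6-diacetoxy-4,5-epoxy-8-(4,4,5,5-tetramethyl-1,3,2-dioxaborolan-2-yloxy)germacr-1(10)E-en-7-yl]prop-2-enoate (ten-membered ring closed, lactone still open; germacrane numbering) | COC(=O)C(=C)[C@@H]1[C@@H](OB2OC(C)(C)C(C)(C)O2)C/C(C)=C/[C@@H](OC(C)=O)C[C@@]3(C)O[C@@H]3[C@H]1OC(C)=O | intermediate
21 | (2S,4R,5R,6S,7R,8S)-2,6-diacetoxy-4,5-epoxygermacra-1(10)E,11(13)-dien-12,8-olide (CNP0270851.2) | C=C1C(=O)O[C@H]2C/C(C)=C/[C@@H](OC(C)=O)C[C@@]3(C)O[C@@H]3[C@@H](OC(C)=O)[C@H]12 | target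

**Totals**
Total step count: 13. Longest linear sequence: 12 steps (steps 1–3 and 5–13, from 1 to 21); step 4 is a one-step side branch.

**Steps most likely to fail, with fallbacks**

Step 13 (ring closure and lactonization). At 2 mM a pinacol allylboronate carrying an ester is a slow nucleophile, and the β,γ-unsaturated aldehyde or the 1,4-related acetate and boronate may decompose first. The fallback sets out from 15 (isolated after the acetylation, before the fluoride treatment) and comes back at 21. Conjugate reduction of the ynoate with [(Ph3P)CuH]6 and trapping of the copper enolate with formaldehyde gives methyl (2Z,4S)-4-acetoxy-4-[(2R,3R)-3-[(2S,3E)-2-acetoxy-6-(tert-butyldimethylsilyloxy)-4-methylhex-3-en-1-yl]-3-methyloxiran-2-yl]-2-(hydroxymethyl)but-2-enoate F1. CBr4/PPh3 turns it into the allylic bromide, the (2E)-2-(bromomethyl) silyl ether F2. HF·pyridine gives the (2E)-2-(bromomethyl) alcohol F3, and Dess–Martin oxidation gives the (2E)-2-(bromomethyl) aldehyde F4. CrCl2 (divalent chromium) in THF at high dilution then closes ring and lactone by a Nozaki–Hiyama-type allylation; the C7/C8 configuration then rests on macrocyclic control instead of reagent geometry.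

Step 11 (hydroalumination and boron homologation). The hydride may attack the acetates, or the alkenylalane may lose its geometry. The fallback sets out from 15 and comes back at 18. Bu3SnH with Pd(PPh3)4 (zerovalent palladium, catalytic) adds syn to the ynoate and gives the α-stannyl enoate, the (2E)-2-(tributylstannyl) silyl ether F5. I2 gives the (2E)-2-iodo enoate F6. Negishi coupling with IZnCH2Bpin (Pd(PPh3)4 cat.) gives the silyl-protected allylboronate F7 with retention, and HF·pyridine then gives 18.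

Step 9 (alkynylation of the epoxy aldehyde). The facial selectivity at an α,β-epoxy aldehyde with a free hydroxyl in the chain may be low. The fallback sets out from 10 and comes back at 15, with the order of C6 and epoxide formation reversed. TEMPO/PhI(OAc)2 oxidizes the primary allylic alcohol to (2E,5S,6E)-9-(tert-butyldimethylsilyloxy)-5-hydroxy-3,7-dimethylnona-2,6-dienal F8. Ac2O/pyridine gives the C2 acetate, (2E,5S,6E)-5-acetoxy-9-(tert-butyldimethylsilyloxy)-3,7-dimethylnona-2,6-dienal F9. The same ProPhenol zinc alkynylation with 13, now on an enal (its best substrate class), gives methyl (4R,5E,8S,9E)-8-acetoxy-12-(tert-butyldimethylsilyloxy)-4-hydroxy-6,10-dimethyldodeca-5,9-dien-2-ynoate F10. VO(acac)2/t-BuOOH epoxidation directed by the C6 hydroxyl (threo through allylic 1,3-strain with the cis methyl) gives methyl (4S)-4-[(2R,3R)-3-[(2S,3E)-2-acetoxy-6-(tert-butyldimethylsilyloxy)-4-methylhex-3-en-1-yl]-3-methyloxiran-2-yl]-4-hydroxybut-2-ynoate F11, and acetylation gives 15.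

**Further compounds**
F1 | step 13 | methyl (2Z,4S)-4-acetoxy-4-[(2R,3R)-3-[(2S,3E)-2-acetoxy-6-(tert-butyldimethylsilyloxy)-4-methylhex-3-en-1-yl]-3-methyloxiran-2-yl]-2-(hydroxymethyl)but-2-enoate | COC(=O)/C(CO)=C\[C@H](OC(C)=O)[C@H]1O[C@]1(C)C[C@H](OC(C)=O)/C=C(\C)CCO[Si](C)(C)C(C)(C)C
F2 | step 13 | methyl (2E,4S)-4-acetoxy-4-[(2R,3R)-3-[(2S,3E)-2-acetoxy-6-(tert-butyldimethylsilyloxy)-4-methylhex-3-en-1-yl]-3-methyloxiran-2-yl]-2-(bromomethyl)but-2-enoate | COC(=O)/C(CBr)=C\[C@H](OC(C)=O)[C@H]1O[C@]1(C)C[C@H](OC(C)=O)/C=C(\C)CCO[Si](C)(C)C(C)(C)C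
F3 | step 13 | methyl (2E,4S)-4-acetoxy-4-[(2R,3R)-3-[(2S,3E)-2-acetoxy-6-hydroxy-4-methylhex-3-en-1-yl]-3-methyloxiran-2-yl]-2-(bromomethyl)but-2-enoate | COC(=O)/C(CBr)=C\[C@H](OC(C)=O)[C@H]1O[C@]1(C)C[C@H](OC(C)=O)/C=C(\C)CCO
F4 | step 13 | methyl (2E,4S)-4-acetoxy-4-[(2R,3R)-3-[(2S,3E)-2-acetoxy-4-methyl-6-oxohex-3-en-1-yl]-3-methyloxiran-2-yl]-2-(bromomethyl)but-2-enoate | COC(=O)/C(CBr)=C\[C@H](OC(C)=O)[C@H]1O[C@]1(C)C[C@H](OC(C)=O)/C=C(\C)CC=O
F5 | step 11 | methyl (2E,4S)-4-acetoxy-4-[(2R,3R)-3-[(2S,3E)-2-acetoxy-6-(tert-butyldimethylsilyloxy)-4-methylhex-3-en-1-yl]-3-methyloxiran-2-yl]-2-(tributylstannyl)but-2-enoate | COC(=O)/C([Sn](CCCC)(CCCC)CCCC)=C\[C@H](OC(C)=O)[C@H]1O[C@]1(C)C[C@H](OC(C)=O)/C=C(\C)CCO[Si](C)(C)C(C)(C)C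
F6 | step 11 | methyl (2E,4S)-4-acetoxy-4-[(2R,3R)-3-[(2S,3E)-2-acetoxy-6-(tert-butyldimethylsilyloxy)-4-methylhex-3-en-1-yl]-3-methyloxiran-2-yl]-2-iodobut-2-enoate | COC(=O)/C(I)=C\[C@H](OC(C)=O)[C@H]1O[C@]1(C)C[C@H](OC(C)=O)/C=C(\C)CCO[Si](C)(C)C(C)(C)C
F7 | step 11 | methyl (2Z,4S)-4-acetoxy-4-[(2R,3R)-3-[(2S,3E)-2-acetoxy-6-(tert-butyldimethylsilyloxy)-4-methylhex-3-en-1-yl]-3-methyloxiran-2-yl]-2-[(4,4,5,5-tetramethyl-1,3,2-dioxaborolan-2-yl)methyl]but-2-enoate | COC(=O)/C(CB1OC(C)(C)C(C)(C)O1)=C\[C@H](OC(C)=O)[C@H]1O[C@]1(C)C[C@H](OC(C)=O)/C=C(\C)CCO[Si](C)(C)C(C)(C)C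
F8 | step 9 | (2E,5S,6E)-9-(tert-butyldimethylsilyloxy)-5-hydroxy-3,7-dimethylnona-2,6-dienal | O=C/C=C(\C)C[C@H](O)/C=C(\C)CCO[Si](C)(C)C(C)(C)C
F9 | step 9 | (2E,5S,6E)-5-acetoxy-9-(tert-butyldimethylsilyloxy)-3,7-dimethylnona-2,6-dienal | O=C/C=C(\C)C[C@H](OC(C)=O)/C=C(\C)CCO[Si](C)(C)C(C)(C)C
F10 | step 9 | methyl (4R,5E,8S,9E)-8-acetoxy-12-(tert-butyldimethylsilyloxy)-4-hydroxy-6,10-dimethyldodeca-5,9-dien-2-ynoate | COC(=O)C#C[C@H](O)/C=C(\C)C[C@H](OC(C)=O)/C=C(\C)CCO[Si](C)(C)C(C)(C)C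
F11 | step 9 | methyl (4S)-4-[(2R,3R)-3-[(2S,3E)-2-acetoxy-6-(tert-butyldimethylsilyloxy)-4-methylhex-3-en-1-yl]-3-methyloxiran-2-yl]-4-hydroxybut-2-ynoate | COC(=O)C#C[C@H](O)[C@H]1O[C@]1(C)C[C@H](OC(C)=O)/C=C(\C)CCO[Si](C)(C)C(C)(C)C
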